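**Retrosynthetic overview**
- Target 17 (3,4,7-tribromo-2-chloro-1H-indole) ⇒ C3–Br by NBS on the free indole ⇒ N–H by sulfonyl removal ⇒ C2–Cl by C2 lithiation/C2Cl6 ⇒ 4,7-dibromo-1-(phenylsulfonyl)indole 13 ⇒ two dehydrogenation stages ⇒ cis-tetrahydroindole 10.
- Feature used: the benzo ring C3a–C4–C5–C6–C7–C7a carries bromine on C4 and C7, the two carbons flanking the fusion bond C3a–C7a, and hydrogen on C5 and C6. C4–C5–C6–C7 is therefore the chain C2–C3–C4–C5 of 2,5-dibromothiophene 1,1-dioxide, and C3a–C7a is the C=C bond of a 2,3-dihydropyrrole.
- Key disconnection: C3a–C4 and C7–C7a by [4+2] cycloaddition of sulfone 3 with enesulfonamide 8, then loss of SO2.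
- Order of ring formation: pyrroline ring first (cyclisation of the sulfonylated amino acetal), six-membered carbocycle second (cycloaddition); the carbocycle is aromatised first, the pyrrole ring second.

Key step: step 4

Remark: benzenesulfonyl is chosen as the nitrogen protecting group (not the more usual tosyl) because it has no benzylic methyl group to compete in the radical bromination of step 6 or to be deprotonated in step 7. Compound 10 is racemic and both of its stereocentres disappear in step 5; the target is achiral.

**Step 1**
Reactants: 1 2,5-dibromothiophene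
Product: 3 2,5-dibromothiophene 1,1-dioxide, via 2,5-dibromothiophene 1-oxide 2 (not isolated)
Conditions: H2O2 (50% aq.), (CF3CO)2O, CH2Cl2, 0 °C to rt
Reagents that add atoms: trifluoroperacetic acid, OOC(=O)C(F)(F)F (made in the flask from hydrogen peroxide, OO, and trifluoroacetic anhydride, FC(F)(F)C(=O)OC(=O)C(F)(F)F)
Why: Two successive electrophilic oxygen transfers from the peracid to sulfur (sulfide to sulfone oxidation) should take place because CF3CO3H is strong enough for the bromine-deactivated thiophene, and the two α-bromines slow the self-dimerisation of the non-aromatic dioxide enough for isolation.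

**Step 2**
Reactants: 4 4,4-diethoxybutan-1-amine; 5 benzenesulfonyl chloride
Product: 6 N-(4,4-diethoxybutyl)benzenesulfonamide
Conditions: Et3N, CH2Cl2, 0 °C to rt
Reagents that add atoms: none
Why: Sulfonylation of the primary amine at nitrogen under basic conditions (sulfonamide formation) is fast and leaves the acid-labile diethyl acetal untouched.

**Step 3**
Reactants: 6 N-(4,4-diethoxybutyl)benzenesulfonamide
Product: 8 1-(phenylsulfonyl)-2,3-dihydro-1H-pyrrole, via 2-ethoxy-1-(phenylsulfonyl)pyrrolidine 7 (not isolated)
Conditions: quinolinium camphorsulfonate (cat.), toluene, reflux, EtOH distilled off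
Reagents that add atoms: none
Why: Acid-catalysed ionisation of the acetal, 5-exo capture of the oxocarbenium ion by the sulfonamide nitrogen to the N,O-acetal 7, and loss of the second ethanol through an N-sulfonyliminium ion that is deprotonated at C3 (cyclisation–elimination of an amino acetal) should give the cyclic enesulfonamide, the buffered weak acid and removal of ethanol driving the equilibrium without dimerising the product.

**Step 4**
Reactants: 3 2,5-dibromothiophene 1,1-dioxide; 8 1-(phenylsulfonyl)-2,3-dihydro-1H-pyrrole
Product: 10 cis-4,7-dibromo-1-(phenylsulfonyl)-2,3,3a,7a-tetrahydro-1H-indole (racemic), via bridged sulfone cycloadduct 9 (not isolated)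
Conditions: 8 (3 equiv), NaHCO3 (solid), toluene, 80 °C, slow addition of 3
Reagents that add atoms: none
Why: The electron-poor, non-aromatic diene C2=C3–C4=C5 of sulfone 3 and the electron-rich C4=C5 bond of enesulfonamide 8 should combine in a concerted, suprafacial Diels–Alder reaction of inverse electron demand that forms C3a–C4 and C7–C7a (indole numbering) and gives the bridged sulfone 9, from which SO2 leaves in a thermally allowed cheletropic step to uncover the 4,7-dibromo-1,3-diene. The closest known reaction type is the cycloaddition of halogenated thiophene 1,1-dioxides with alkenes, enol ethers and enamines followed by extrusion of SO2. The six-membered carbocycle is closed by intermolecular [4+2] cycloaddition across the ring alkene of the preformed five-membered ring, and no other ring is formed. The two new stereocentres C3a and C7a come out cis because both new bonds are made on one face of the cis ring alkene of 8; the product is racemic, endo and exo forms of 9 converge on it, and both centres are removed in step 5. The step needs the cross-cycloaddition to outrun self-dimerisation of 3 and further cycloaddition of 10, which the donor–acceptor pairing, the two α-bromines, the excess of 8 and the slow addition of 3 should secure, and it needs no regiocontrol because the diene is symmetric. NaHCO3 and the moderate temperature guard against acid-promoted aromatisation of 10 by loss of the sulfonamide nitrogen from C7a.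

**Step 5**
Reactants: 10 cis-4,7-dibromo-1-(phenylsulfonyl)-2,3,3a,7a-tetrahydro-1H-indole
Product: 11 4,7-dibromo-1-(phenylsulfonyl)indoline
Conditions: DDQ (1.1 equiv), toluene, rt
Reagents that add atoms: none
Why: DDQ dehydrogenation (hydride abstraction from the allylic C7a–H or C3a–H, then loss of the adjacent proton from the cyclohexadienyl cation) should aromatise the carbocycle, remove both stereocentres and leave the bromines and the sulfonamide untouched.

**Step 6**
Reactants: 11 4,7-dibromo-1-(phenylsulfonyl)indoline
Product: 13 4,7-dibromo-1-(phenylsulfonyl)-1H-indole, via 3,4,7-tribromo-1-(phenylsulfonyl)indoline 12 (not isolated)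
Conditions: NBS (1.05 equiv), AIBN (cat.), PhCF3, 80 °C; then Et3N, rt
Reagents that add atoms: none
Why: Wohl–Ziegler radical bromination should occur at C3, the only benzylic C–H position of 11, and base-induced E2 loss of HBr across C2–C3 from 12 is driven by formation of the aromatic pyrrole ring.

**Step 7**
Reactants: 13 4,7-dibromo-1-(phenylsulfonyl)-1H-indole
Product: 15 4,7-dibromo-2-chloro-1-(phenylsulfonyl)-1H-indole, via 2-lithioindole 14 (not isolated)
Conditions: LiN(iPr)2 (1.05 equiv), THF, −78 °C; then C2Cl6, −78 °C to rt
Reagents that add atoms: hexachloroethane, ClC(Cl)(Cl)C(Cl)(Cl)Cl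
Why: The N-sulfonyl group acidifies C2–H and directs its deprotonation by the non-nucleophilic amide base at −78 °C (directed lithiation of a 1-sulfonylindole), where the aryl bromides should neither exchange nor eliminate, and the 2-lithioindole 14 takes a positive chlorine from hexachloroethane.

**Step 8**
Reactants: 15 4,7-dibromo-2-chloro-1-(phenylsulfonyl)-1H-indole
Product: 16 4,7-dibromo-2-chloro-1H-indole
Conditions: KOH, 1,4-dioxane/H2O, 60 °C; then aq. NH4Cl; product used at once
Reagents that add atoms: none
Why: Hydroxide attacks the sulfonyl sulfur and expels the indolide, a good leaving group here because of the three halogens (base hydrolysis of an N-sulfonylindole), and the alcohol-free medium avoids N-alkylation by a sulfonate ester.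

**Step 9**
Reactants: 16 4,7-dibromo-2-chloro-1H-indole
Product: 17 3,4,7-tribromo-2-chloro-1H-indole
Conditions: NBS (1.0 equiv), DMF, 0 °C
Reagents that add atoms: N-bromosuccinimide, O=C1CCC(=O)N1Br
Why: Electrophilic aromatic substitution of the free indole by NBS should go to C3, its most nucleophilic carbon and the only open position of the pyrrole ring, while the halogen-deactivated benzo ring does not react with one equivalent at 0 °C.

**Compound list**
1 | 2,5-dibromothiophene | Brc1ccc(Br)s1 | starting material
2 | 2,5-dibromothiophene 1-oxide | O=S1C(Br)=CC=C1Br | intermediate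
3 | 2,5-dibromothiophene 1,1-dioxide | O=S1(=O)C(Br)=CC=C1Br | intermediate
4 | 4,4-diethoxybutan-1-amine | CCOC(CCCN)OCC | starting material
5 | benzenesulfonyl chloride | O=S(=O)(Cl)c1ccccc1 | starting material
6 | N-(4,4-diethoxybutyl)benzenesulfonamide | CCOC(CCCNS(=O)(=O)c1ccccc1)OCC | intermediate
7 | 2-ethoxy-1-(phenylsulfonyl)pyrrolidine (racemic, one enantiomer drawn) | CCO[C@H]1CCCN1S(=O)(=O)c1ccccc1 | intermediate
8 | 1-(phenylsulfonyl)-2,3-dihydro-1H-pyrrole | O=S(=O)(N1CCC=C1)c1ccccc1 | intermediate
9 | 4,7-dibromo-1-(phenylsulfonyl)-2,3,3a,4,7,7a-hexahydro-1H-4,7-epithioindole 8,8-dioxide (racemic, cis-fused; endo isomer drawn, pyrrolidine ring anti to the SO2 bridge) | O=S(=O)(c1ccccc1)N1CC[C@@H]2[C@H]1[C@]1(Br)C=C[C@@]2(Br)S1(=O)=O | intermediate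
10 | cis-4,7-dibromo-1-(phenylsulfonyl)-2,3,3a,7a-tetrahydro-1H-indole (racemic, H-3a and H-7a on the same face, one enantiomer drawn) | O=S(=O)(c1ccccc1)N1CC[C@H]2C(Br)=CC=C(Br)[C@@H]12 | intermediate
11 | 4,7-dibromo-1-(phenylsulfonyl)indoline | O=S(=O)(c1ccccc1)N1CCc2c(Br)ccc(Br)c12 | intermediate
12 | 3,4,7-tribromo-1-(phenylsulfonyl)indoline (racemic, one enantiomer drawn) | O=S(=O)(c1ccccc1)N1C[C@@H](Br)c2c(Br)ccc(Br)c12 | intermediate
13 | 4,7-dibromo-1-(phenylsulfonyl)-1H-indole | O=S(=O)(c1ccccc1)n1ccc2c(Br)ccc(Br)c12 | intermediate
14 | 4,7-dibromo-2-lithio-1-(phenylsulfonyl)-1H-indole | [Li]c1cc2c(Br)ccc(Br)c2n1S(=O)(=O)c1ccccc1 | intermediate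
15 | 4,7-dibromo-2-chloro-1-(phenylsulfonyl)-1H-indole | Clc1cc2c(Br)ccc(Br)c2n1S(=O)(=O)c1ccccc1 | intermediate
16 | 4,7-dibromo-2-chloro-1H-indole | Clc1cc2c(Br)ccc(Br)c2[nH]1 | intermediate
17 | 3,4,7-tribromo-2-chloro-1H-indole | Clc1[nH]c2c(Br)ccc(Br)c2c1Br | target

**Step count**
Total steps: 9. Longest linear sequence: 8 steps (steps 2 to 9, from 4,4-diethoxybutan-1-amine 4).

**Steps most likely to fail**

1. Step 4. The sulfone diene may dimerise, or add to the product diene, faster than it meets the enesulfonamide. The dihydroarene may also aromatise with ring opening, by expulsion of the sulfonamide nitrogen from C7a, which leads to a dead end. The fallback sets out from 3 and replaces the dienophile by purchased tert-butyl 2,3-dihydro-1H-pyrrole-1-carboxylate (CC(C)(C)OC(=O)N1CCC=C1). Its carbamate nitrogen is a much poorer leaving group, and it can be used in large excess. Cycloaddition and SO2 loss in toluene at 80 °C should pass through tert-butyl 4,7-dibromo-2,3,3a,4,7,7a-hexahydro-1H-4,7-epithioindole-1-carboxylate 8,8-dioxide F1 to tert-butyl cis-4,7-dibromo-2,3,3a,7a-tetrahydro-1H-indole-1-carboxylate F2. DDQ should then give tert-butyl 4,7-dibromoindoline-1-carboxylate F3, and CF3CO2H in CH2Cl2 should free 4,7-dibromoindoline F4. Sulfonylation with 5 in pyridine at 60 °C comes back to the route at 11.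

2. Step 6. Hydrogen abstraction at C3 next to the peri bromine may be slow, so that ionic bromination of the benzo ring para to nitrogen, or addition of bromine to the newly formed C2=C3 bond, takes over. The fallback sets out from 11 and moves the dehydrogenation to the free amine. CF3SO3H in 1,2-dichloroethane at 80 °C should cleave the N-aryl sulfonamide to 4,7-dibromoindoline F4, the amine already met in the fallback to step 4. MnO2 in toluene at 80 °C should dehydrogenate it to 4,7-dibromo-1H-indole F5. NaH followed by 5 in DMF at 0 °C to rt restores the sulfonyl group and comes back to the route at 13.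

3. Step 8. Once the sulfonyl group is gone, the N–H 2-chloroindole with a free C3 position may decompose on work-up and handling, by acid-catalysed hydrolysis to the oxindole or by oligomerisation. The fallback sets out from 15 and reverses the order of the last two operations. Br2 with NaOAc in AcOH at 50 °C should brominate C3 of the protected indole to 3,4,7-tribromo-2-chloro-1-(phenylsulfonyl)-1H-indole F6. KOH in 1,4-dioxane/H2O at 60 °C then removes the sulfonyl group and comes back to the route at 17, so that 16 is never handled.

**Further compounds**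
F1 | step 4 | tert-butyl 4,7-dibromo-2,3,3a,4,7,7a-hexahydro-1H-4,7-epithioindole-1-carboxylate 8,8-dioxide (racemic, cis-fused, endo isomer drawn) | CC(C)(C)OC(=O)N1CC[C@@H]2[C@H]1[C@]1(Br)C=C[C@@]2(Br)S1(=O)=O
F2 | step 4 | tert-butyl cis-4,7-dibromo-2,3,3a,7a-tetrahydro-1H-indole-1-carboxylate (racemic, one enantiomer drawn) | CC(C)(C)OC(=O)N1CC[C@H]2C(Br)=CC=C(Br)[C@@H]12
F3 | step 4 | tert-butyl 4,7-dibromoindoline-1-carboxylate | CC(C)(C)OC(=O)N1CCc2c(Br)ccc(Br)c12
F4 | step 4 | 4,7-dibromoindoline | Brc1ccc(Br)c2c1CCN2
F5 | step 6 | 4,7-dibromo-1H-indole | Brc1ccc(Br)c2[nH]ccc12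
F6 | step 8 | 3,4,7-tribromo-2-chloro-1-(phenylsulfonyl)-1H-indole | Clc1c(Br)c2c(Br)ccc(Br)c2n1S(=O)(=O)c1ccccc1
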